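Monday's flask has stopped. The meeting had this before it:

| setting | Monday's | Thursday's | flask |
|---|---|---|---|
| starting material | 0.050 M | 0.025 M | 0.050 M |
| second substrate | 0.10 M | 0.10 M | 0.100 M |
| free enzyme | 25 µM | 25 µM | 25 µM |
| temperature | 40 °C | 25 °C | 40 °C |
| remark | the very flask that is asked about, followed so far | run made earlier |  |
| time |  |  | 6.0 h |

| run | time / min | target / % | starting material / % |
|---|---|---|---|
| Monday's | 40.0 | 26.6 | 73.9 |
| Monday's | 80.0 | 28.2 | 72.2 |
| Monday's | 120 | 27.9 | 72.1 |
| Monday's | 180 | 27.8 | 71.9 |
| Monday's | 240 | 28.0 | 71.8 |
| Monday's | 300 | 27.8 | 71.9 |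
| Thursday's | 4.00 | 1.7 | 98.2 |
| Thursday's | 8.00 | 3.9 | 96.6 |
| Thursday's | 12.0 | 5.4 | 94.4 |
| Thursday's | 15.0 | 6.4 | 93.6 |
| Thursday's | 20.0 | 8.5 | 91.1 |
| Thursday's | 25.0 | 10.2 | 89.7 |
| Thursday's | 30.0 | 12.3 | 87.6 |

(scatter of a reading: 0.3 percentage points)

* target, in percent of the starting material first charged, at 6.0 h
* the remedy with the largest gain of target, or "none" below 2 percentage points (dusk / noon / autumn / winter / midnight / none)
* target present, with what was taken out counted in, in percent of the starting material first charged, after dusk
* target present, with what was taken out counted in, in percent of the starting material first charged, after winter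

- dusk: at 6.0 h add free enzyme, 50.0% of the amount charged, then wait 12 h
- noon: at 6.0 h add second substrate, 100% of the amount charged, then wait 12 h
- autumn: change nothing and wait 12 h more
- winter: at 6.0 h raise the temperature by 20 K, then wait 12 h
- midnight: at 6.0 h take out 90% of the target then present, then wait 12 h

- removed target is counted in
- additions bring no volume worth counting

The bench chemist reported that Monday's run has stood still since 120 min, at a mean reading of 27.9% target. He added that target and starting material together still close the balance, at 99.7% in the last reading.

The analyst then asked which one concentration sets the order of the rate. She observed that in Monday's flask 71.9% of the starting material remains, more than the target made, yet target no longer moves beyond the scatter. So she concluded that, at this stop in Monday's flask, starting material does not set the order, and that the concentration which does was never read.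

The bench chemist argued that this unread quantity was free enzyme still at work. The analyst argued for second substrate, lost by some side route although charged at 2.00 equivalents. She conceded that the readings do not separate the two, and that Thursday's run, still climbing at 12.3% after 30.0 min, shows no stop to compare.

The chair committed the meeting to second substrate, as a wager, and asked for one number: the reagent share, meaning target at the stop per second substrate charged. Monday's readings give 0.0139 M of target from 0.10 M, so the reagent share reads 13.9%.

On this reckoning Monday's flask stays near 27.9% at 6.0 h. On the same wager, waiting, free enzyme, heat and removal are reckoned to add nothing to it, so dusk and winter are reckoned to end there too. Noon's fresh dose is reckoned to yield the same share of itself, a gain of 28 percentage points.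

The forecast, which differs on the remedy, gave 28% now, dusk as best, 39% after dusk and 28% after winter, since the runs “point to enzyme death, not equilibrium”.

The flask gives 28.0% at 6.0 h. The best remedy is noon, whose gain of 28 points is the largest, while dusk ends at 28.0% and winter at 28.0%.

    second substrate → decomposed reagent (k = 0.0685 min⁻¹, Ea = 82.0 kJ mol⁻¹)
    first complex → loaded enzyme + first product (k = 1040 min⁻¹, Ea = 58.0 kJ mol⁻¹)
    second substrate + loaded enzyme ⇌ second complex (K = 16.0 L mol⁻¹, k = 33800 L mol⁻¹ min⁻¹, Ea = 44.0 kJ mol⁻¹, ΔH = 29.0 kJ mol⁻¹)
    starting material + free enzyme ⇌ first complex (K = 28.0 L mol⁻¹, k = 32400 L mol⁻¹ min⁻¹, Ea = 47.0 kJ mol⁻¹, ΔH = −1.00 kJ mol⁻¹)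
    second complex → free enzyme + target (k = 50.0 min⁻¹, Ea = 83.0 kJ mol⁻¹)
    free enzyme → unfolded enzyme (k = 9.55 × 10⁻⁵ min⁻¹, Ea = 269 kJ mol⁻¹)
    (constants at 40 °C)

At 360 min Monday's flask holds 0% of its second substrate, the limiting reagent, with 0.0860 M of decomposed reagent beside 0.0140 M of target. The neighbour charged with 0.40 M of second substrate tests the share. Carried over unchanged, 13.9% reckons 0.0556 M of target, which is 111% of the starting material and more than its charge of 0.050 M. That neighbour instead gives 60.2% target, beside 0.370 M of decomposed reagent. Its reagent share is 7.53%, about half of Monday's.

The numbers in the tables were generated by integration for an exercise; scatter was added.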